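## Structural features

The target is a cyclohexene (C1–C6) cis-fused across C1–C6 to an oxirane, that is, a 7-oxabicyclo[4.1.0]hept-4-ene. C1 is a fully substituted oxirane carbon that also carries the exocyclic methylene C7 as a benzoate. Four contiguous stereocentres run C6–C1–C2–C3: the C2 acetoxy group lies on the face of C7 and opposite to the oxirane oxygen, and the allylic C3 benzoyloxy group is trans to the C2 acetoxy group and therefore on the oxirane face. The vinyl epoxide is the fragile unit (acid, soft nucleophiles in SN2′ mode, zerovalent palladium). The three esters sit on 1,2- and 1,3-related oxygens, so base invites acyl migration, and every cyclohexadiene on the way is one elimination away from an arene. The real difficulty is twofold: an oxygen must be placed on the hindered quaternary C1 on the face opposite to the C2 oxygen with the alkene left at C4=C5, and two neighbouring secondary oxygens must end up trans with different acyl groups. The plan uses the fact that a C1–C6 oxirane beside a C4=C5 alkene is the allylic transposition of a C1–O–O–C4 bridge across a C5=C6 alkene. A [4+2] addition of dioxygen to a C1=C6–C5=C4 diene can therefore deliver the C1 oxygen and fix its face, and a deoxygenation can fold the bridge into the epoxide. C2 and C3 with cis oxygens map onto an enantiopure arene cis-dihydrodiol, which leaves only C3 to be inverted.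

## Logic of the disconnections

11 ⇒ 10. The acetyl C–O bond at C2 is cut first. This acyl group is the smallest and is placed on the most hindered hydroxyl, so it is best added when nothing else is free. The gain is a mono-alcohol with every other group final. The forward step must acylate C2–OH faster than the neighbouring C3 benzoate can migrate.

10 ⇒ 9. The C3–O bond is cut with inversion, so the benzoate oxygen of 10 is not the hydroxyl oxygen of 9. This turns the trans C2/C3 pattern into the cis diol that an arene dihydrodiol supplies, and installs the C3 benzoate in the same operation. The forward step must activate only the allylic C3 hydroxyl, displace it by SN2 and not SN2′, and leave the vinyl epoxide alone.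

9 ⇒ 8. The two hydroxyls are tied into one cyclic silylene (two O–Si bonds). A cis-fused, fluoride-labile ring on C2/C3 is the face-directing element for the earlier steps and can be removed without the acid that an acetal would need. The forward cleavage must be buffered so that neither the epoxide opens nor the C7 benzoate migrates.

8 ⇒ 7. The C6–O bond is cut and the lost oxygen is restored on C4 as the second peroxide oxygen, with the alkene returned from C4=C5 to C5=C6. The oxirane, its face and the hindered C1–O bond are thereby traced to one peroxide bridge. The forward deoxygenation must remove the oxygen on C4 and not that on C1, and must close onto C6 on the face the bridge occupies.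

7 ⇒ 6. Both bridge C–O bonds (C1–O and C4–O) are cut in a retro-[4+2]. Two stereocentres and the quaternary C–O bond then come from a flat diene and a two-atom dienophile. The forward addition must occur anti to the C2/C3 silylene and must outrun ene reaction at the allylic hydrogens.

6 ⇒ 4 + 5. The ester C–O bond at C7 is cut. The benzoate is wanted in the target, so it also serves as the protection of the primary alcohol through the oxidation steps at no cost in steps. The forward acylation meets only one free hydroxyl.

4 ⇒ 2 + 3. The C1–C7 bond is cut at the vinylic carbon. This reduces the carbon skeleton to a halodiene with one-carbon fragment 3 as the partner. The forward coupling must be neutral and mild enough for a diene prone to dimerise or aromatise.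

2 ⇒ 1. The two O–Si bonds are cut, which leads to the commercial enantiopure diol 1 that already holds C2 and C3 in the correct absolute sense. The forward silylation must keep the acid-sensitive diene diol buffered.

## Other disconnections considered

Alternative 1: The cut is the C1–C6 ring bond, read backwards as a [3,3] shift. Cyclohexene carboxylic acid A1 (C1 and C6 as 4-methoxybenzyl ethers, C2 and C3 as silyl ethers, C7 as the carboxyl) would come from lactone A2. A2 is a six-membered ring of C7, C1, C2, C3, C4 and oxygen with an (E)-2-alkoxyvinyl arm (C5=C6) on C4. In the forward step the silyl ketene acetal of A2 would rearrange through a boat-like array, joining C1 to C6, breaking C4–O and leaving the C4=C5 alkene.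
- In its favour: the whole C1–C7 skeleton, the absolute configuration and the trans C2/C3 oxygens would come from the D-gluco uronate pool, so no inversion at C3 is needed. On that point it is better than the chosen plan. The quaternary C1 would be set by suprafacial chirality transfer from C4, which is as predictable as the anti cycloaddition chosen here. No tin, light or peroxide is involved.
- Against it here: A1 is far from the target. The C1 and C6 oxygens arrive as two ethers on opposite faces, so the oxirane needs unmasking, activation of C6 and closure with inversion. The carboxyl must be reduced and benzoylated. The two identical silyl ethers at C2 and C3 must be told apart. Enolisation of A2 places an enolate next to the C2 silyloxy group, so β-elimination threatens.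
- Comparison: structurally the alternative builds the carbocycle while the chosen plan buys it. Mechanistically both rest on a pericyclic step with a defined face. In step economy, making A2 and then finishing from A1 should need well over twice the eight steps planned here.

Alternative 2: The cut removes C1–C6 and C6–O together and leads to the open-chain sulfonium salt A4. A4 is a C1 ketone with silyloxy groups on C7, C2 and C3, a (Z)-C4=C5 alkene and a tetrahydrothiophenium group on C6. In the forward step a carbonate base would form the allylic ylide at C6, which would add to the C1 carbonyl. The resulting alkoxide would displace the sulfide at C6, giving the tris(silyl ether) A3.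
- In its favour: carbocycle, oxirane and two stereocentres would arise in one operation. That is more complexity per step than the chosen key step offers, so it is better on that point. The alkene is already at C4=C5, and the trans C2/C3 diol could be taken from a tartrate-type pool without inversion.
- Against it here: the face of carbonyl addition relative to C2 would be decided only by the conformations of an acyclic α-silyloxy ketone, whereas the chosen plan uses a rigid cis-fused ring. The C2 hydrogen is α to the ketone and β to the C3 silyloxy group, so epimerisation and elimination are open under the base. Ylide formation at a ring carbon of the thiophenium followed by [2,3] shift of the allyl group competes. The three oxygens of A3 carry the same silyl group, so two secondary ethers must be unmasked selectively.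
- Comparison: structurally it forms more bonds in the key step. Mechanistically it is a stepwise ionic cascade with less secure facial control. In step economy, the assembly of A4 and about five steps after A3 should make it clearly longer than eight steps.

Alternative 3: The cut takes out C2–C3 and C1–C6 in a retro-[4+2]. Cycloadduct A5 (C1 bearing bromine and the formyl carbon C7, C2 acetate, C3 benzoate, C6 silyl ether) would come from diene A6 and dienophile A7. In the forward step a chiral oxazaborolidinium Lewis acid would bind the formyl group of A7 and the diene would add endo to it, setting four stereocentres. Reduction and benzoylation at C7 and release of the C6 oxygen would then close the oxirane by displacing bromide at C1 with inversion.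
- In its favour: it is the most convergent plan. Acetate on C2 and benzoate on C3 would arrive trans and already differentiated from the alkene geometries, with no diol protection, no inversion and no choice between two hydroxyls. That is better than the chosen plan. The step count could equal or undercut eight.
- Against it here: A7 is a β-acyloxy bromoacrolein, less reactive and more fragile than the parent dienophile. A6 has donors at both termini, so the regiochemistry rests on the difference between a silyloxy and an acyloxy group. A silyl dienol ether is exposed to cleavage by a strong Lewis acid. The absolute configuration would depend on catalyst performance with an untried pair of partners, whereas the chosen plan inherits it from an enantiopure starting material and is better on that point. The oxirane closure would need SN2 at a tertiary bromide while an alkoxide sits 1,3 to two esters.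
- Comparison: mechanistically both plans fix the face in a [4+2] step, here by a catalyst and in the chosen plan by a covalently attached ring. In step economy it is potentially equal or better, but its risk is concentrated in the first bond-forming step.

Key step: step 5

Remark on the chemistry: locants follow the target (C1 quaternary oxirane carbon, C7 its exocyclic methylene, C2 acetoxy carbon, C3 benzoyloxy carbon, C4=C5, C6 oxirane CH). The configurations of 1, 7, 8 and 11 are mutually consistent: the C2/C3 oxygens of the (1S,2S) diol lie on the C7 face, and the peroxide and oxirane lie on the opposite face. No structure needed correction.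

## Route

Step 1
Reactants: 1 (1S,2S)-3-bromocyclohexa-3,5-diene-1,2-diol
Product: 2 (3aS,7aS)-4-bromo-2,2-di-tert-butyl-3a,7a-dihydro-1,3,2-benzodioxasilole
Conditions: t-Bu2Si(OTf)2, 2,6-lutidine, CH2Cl2, 0 °C
Reagents that add atoms: di-tert-butylsilyl bis(trifluoromethanesulfonate), CC(C)(C)[Si](OS(=O)(=O)C(F)(F)F)(OS(=O)(=O)C(F)(F)F)C(C)(C)C
Why: Silylene formation from a cis-1,2-diol and a silyl bis(triflate); the cis oxygens close a five-membered dioxasilolane, excess lutidine traps the triflic acid so the diene diol does not dehydrate to a phenol, and no stereocentre is touched.

Step 2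
Reactants: 2 (3aS,7aS)-4-bromo-2,2-di-tert-butyl-3a,7a-dihydro-1,3,2-benzodioxasilole; 3 (tributylstannyl)methanol
Product: 4 [(3aR,7aS)-2,2-di-tert-butyl-3a,7a-dihydro-1,3,2-benzodioxasilol-4-yl]methanol
Conditions: Pd(PPh3)4 (5 mol %), 1,4-dioxane, 80 °C, dark
Reagents that add atoms: none
Why: Stille cross-coupling (hydroxymethylation): zerovalent palladium inserts into the vinylic C–Br bond, the α-oxygenated methyl group transfers from tin in preference to butyl, and reductive elimination forms C1–C7; the neutral medium and the silylene keep the diene from aromatising.

Step 3
Reactants: 4 [(3aR,7aS)-2,2-di-tert-butyl-3a,7a-dihydro-1,3,2-benzodioxasilol-4-yl]methanol; 5 benzoyl chloride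
Product: 6 [(3aR,7aS)-2,2-di-tert-butyl-3a,7a-dihydro-1,3,2-benzodioxasilol-4-yl]methyl benzoate
Conditions: pyridine, DMAP (cat.), CH2Cl2, 0 °C to rt
Reagents that add atoms: none
Why: Nucleophile-catalysed O-acylation of the only free (primary allylic) hydroxyl; the benzoate is a target group and also protects C7–OH through the oxidation steps.

Step 4
Reactants: 6 [(3aR,7aS)-2,2-di-tert-butyl-3a,7a-dihydro-1,3,2-benzodioxasilol-4-yl]methyl benzoate
Product: 7 (1R,2S,3S,4R)-1-(benzoyloxymethyl)-2,3-(di-tert-butylsilanediyldioxy)-1,4-epidioxycyclohex-5-ene (target locants; peroxide bridge anti to the silylene)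
Conditions: O2, tetraphenylporphyrin (cat.), hν (visible), CH2Cl2, −30 °C
Reagents that add atoms: dioxygen, O=O
Why: Photosensitised singlet-oxygen [4+2] cycloaddition to the ring-locked s-cis diene; the dienophile approaches the face opposite to the cis-fused di-tert-butylsilylene, which sets C1 and C4 together, and the cisoid diene reacts by cycloaddition faster than by ene reaction at the C7 or ring allylic hydrogens.

Step 5
Reactants: 7 (1R,2S,3S,4R)-1-(benzoyloxymethyl)-2,3-(di-tert-butylsilanediyldioxy)-1,4-epidioxycyclohex-5-ene
Product: 8 (1S,2S,3S,6S)-1-(benzoyloxymethyl)-2,3-(di-tert-butylsilanediyldioxy)-7-oxabicyclo[4.1.0]hept-4-ene (oxirane anti to the silylene)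
Conditions: PPh3, CH2Cl2 (dry), −20 °C to rt
Reagents that add atoms: none
Why: This is the deoxygenative contraction of an unsaturated bicyclic 1,4-endoperoxide by a trivalent phosphorus reagent, the known way from such peroxides to 3,4-epoxycycloalkenes. Phosphorus attacks the peroxide oxygen on the secondary carbon C4 in an SN2 step at oxygen, the O–O bond breaks, and a C4 alkoxyphosphonium ion is left facing the C1 alkoxide. That alkoxide, held on the same face, adds to C6 while the C5=C6 π bond moves to C4=C5 and Ph3PO departs from C4, a syn SN2′ displacement. The oxirane thus closes in a 3-exo-trig mode with allylic transposition. The one new stereocentre, C6, is set by the tether: the attacking oxygen is bound to C1 on the face chosen in the cycloaddition, so the C6–O bond can form only there and the epoxide is cis-fused and anti to the silylene. The selectivity needed is the site of phosphorus attack, since attack at the C1 oxygen would lead to the C4–C5 epoxide; the C1 oxygen is shielded by the quaternary centre, the C7 benzoyloxymethyl group and C2, whereas the C4 oxygen sits on a secondary carbon, and the bulky triarylphosphine magnifies that difference. Cold, dry, base-free conditions are chosen so that reduction to the ene-diol, base-induced isomerisation to a hydroxy enone and thermal bis-epoxide formation do not compete; the esters and the silylene are inert to the phosphine.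

Step 6
Reactants: 8 (1S,2S,3S,6S)-1-(benzoyloxymethyl)-2,3-(di-tert-butylsilanediyldioxy)-7-oxabicyclo[4.1.0]hept-4-ene
Product: 9 (1R,2S,3S,6S)-1-(benzoyloxymethyl)-7-oxabicyclo[4.1.0]hept-4-ene-2,3-diol (cis diol, anti to the oxirane)
Conditions: HF·pyridine, pyridine, THF, 0 °C
Reagents that add atoms: none
Why: Fluoride-induced cleavage of the strained five-membered silylene, driven by Si–F bond formation; the excess pyridine keeps the medium too weakly acidic to open the vinyl epoxide and free of alkoxide, so the C7 benzoate should stay in place.

Step 7
Reactants: 9 (1R,2S,3S,6S)-1-(benzoyloxymethyl)-7-oxabicyclo[4.1.0]hept-4-ene-2,3-diol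
Product: 10 (1R,2S,3R,6S)-3-benzoyloxy-1-(benzoyloxymethyl)-7-oxabicyclo[4.1.0]hept-4-en-2-ol (C3 benzoate trans to C2–OH)
Conditions: PhCO2H, PPh3, DIAD, THF, 0 °C to rt
Reagents that add atoms: benzoic acid, OC(=O)c1ccccc1
Why: Mitsunobu reaction: the oxyphosphonium ion at the allylic C3 is displaced by benzoate in an SN2 step with inversion, which sets the C2/C3 trans relationship; the C2 hydroxyl is neither allylic nor accessible (it is flanked by quaternary C1), and being cis to the C3 leaving group it cannot close an epoxide.

Step 8
Reactants: 10 (1R,2S,3R,6S)-3-benzoyloxy-1-(benzoyloxymethyl)-7-oxabicyclo[4.1.0]hept-4-en-2-ol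
Product: 11 (1S,2S,3R,6S)-2-acetoxy-3-benzoyloxy-1-(benzoyloxymethyl)-7-oxabicyclo[4.1.0]hept-4-ene (target)
Conditions: Ac2O, pyridine, DMAP (cat.), CH2Cl2, 0 °C to rt
Reagents that add atoms: acetic anhydride, CC(=O)OC(C)=O
Why: DMAP-catalysed O-acetylation of the remaining secondary hydroxyl with retention (the C2–O bond is not touched); excess anhydride should make acetylation faster than benzoyl migration from O3.

## Compound list

1 | (1S,2S)-3-bromocyclohexa-3,5-diene-1,2-diol (cis diol) | O[C@H]1[C@@H](O)C=CC=C1Br | starting material
2 | (3aS,7aS)-4-bromo-2,2-di-tert-butyl-3a,7a-dihydro-1,3,2-benzodioxasilole | O1[C@H]2[C@@H](O[Si]1(C(C)(C)C)C(C)(C)C)C=CC=C2Br | intermediate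
3 | (tributylstannyl)methanol | CCCC[Sn](CCCC)(CCCC)CO | starting material
4 | [(3aR,7aS)-2,2-di-tert-butyl-3a,7a-dihydro-1,3,2-benzodioxasilol-4-yl]methanol | O1[C@H]2[C@@H](O[Si]1(C(C)(C)C)C(C)(C)C)C=CC=C2CO | intermediate
5 | benzoyl chloride | O=C(Cl)c1ccccc1 | starting material
6 | [(3aR,7aS)-2,2-di-tert-butyl-3a,7a-dihydro-1,3,2-benzodioxasilol-4-yl]methyl benzoate | O1[C@H]2[C@@H](O[Si]1(C(C)(C)C)C(C)(C)C)C=CC=C2COC(=O)c1ccccc1 | intermediate
7 | (1R,2S,3S,4R)-1-(benzoyloxymethyl)-2,3-(di-tert-butylsilanediyldioxy)-1,4-epidioxycyclohex-5-ene, peroxide anti to the silylene | O1[C@H]2[C@@H](O[Si]1(C(C)(C)C)C(C)(C)C)[C@H]1C=C[C@]2(COC(=O)c2ccccc2)OO1 | intermediate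
8 | (1S,2S,3S,6S)-1-(benzoyloxymethyl)-2,3-(di-tert-butylsilanediyldioxy)-7-oxabicyclo[4.1.0]hept-4-ene, oxirane anti to the silylene | O1[C@H]2[C@@H](O[Si]1(C(C)(C)C)C(C)(C)C)C=C[C@@H]1O[C@@]12COC(=O)c1ccccc1 | intermediate
9 | (1R,2S,3S,6S)-1-(benzoyloxymethyl)-7-oxabicyclo[4.1.0]hept-4-ene-2,3-diol | O[C@H]1[C@@H](O)C=C[C@@H]2O[C@@]21COC(=O)c1ccccc1 | intermediate
10 | (1R,2S,3R,6S)-3-benzoyloxy-1-(benzoyloxymethyl)-7-oxabicyclo[4.1.0]hept-4-en-2-ol | O[C@H]1[C@H](OC(=O)c2ccccc2)C=C[C@@H]2O[C@@]21COC(=O)c1ccccc1 | intermediate
11 | (1S,2S,3R,6S)-2-acetoxy-3-benzoyloxy-1-(benzoyloxymethyl)-7-oxabicyclo[4.1.0]hept-4-ene | CC(=O)O[C@H]1[C@H](OC(=O)c2ccccc2)C=C[C@@H]2O[C@@]21COC(=O)c1ccccc1 | target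

## Step count and least certain steps

Total step count: 8. Longest linear sequence: 8 steps (1 to 11).

Step 5 (key step). The most likely failure is loss of regiocontrol in the oxygen abstraction. If the phosphine and both oxygens equilibrate through a cyclic dialkoxyphosphorane before the SN2′ closure, departure of the phosphine oxide from the tertiary allylic C1 can compete and the oxirane would close across C4–C5. Traces of water would divert the phosphonium intermediate to plain reduction. The fallback separates reduction from activation. Setting out from 7, the O–O bond would be reduced with thiourea in MeOH to the cis-ene-1,4-diol F1. F1 would then be treated with PPh3 and DIAD in THF without an acid partner. Only the secondary allylic C4 hydroxyl should be activated as its oxyphosphonium ion, and the tertiary C1 oxygen would close onto C6 by the same syn SN2′ path. The route is rejoined at 8.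

Step 2. The likely failure is thermal Diels–Alder dimerisation or aromatisation of the diene at the temperature needed for oxidative addition to the vinyl bromide, together with slow hydroxymethyl transfer and competing butyl transfer. The fallback avoids palladium and heat. Setting out from 2, bromine–lithium exchange with tert-butyllithium in Et2O at −78 °C would give the vinyllithium F2, which is not isolated. F2 would be formylated with DMF to the dienal F3. A Luche reduction (NaBH4, CeCl3·7H2O, MeOH, −40 °C) would then give 4, where the route continues.

Step 6. The likely failure is opening of the allylic epoxide by hydrogen fluoride at C6, or benzoyl migration from O7 to the newly freed O2. The fallback changes the order of events so that the epoxide never meets the fluoride reagent. Setting out from 7, the silylene would be cleaved with HF·pyridine at the peroxide stage to the endoperoxide diol F4. The phosphine contraction of step 5 would then be carried out on F4 and would lead directly to 9.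

Step 7. The likely failure is insufficient site selection between the two hydroxyls, allylic transposition by benzoate attack at C5, or elimination of the activated C3 oxygen towards an arene oxide. The fallback differentiates the hydroxyls by protection before the inversion. Setting out from 9, the less hindered allylic C3 hydroxyl would be silylated (TESCl, imidazole, CH2Cl2, −40 °C) to the mono-silyl ether F5. Acetylation of C2 (Ac2O, DMAP, pyridine) would give the acetate silyl ether F6. Buffered HF·pyridine would release the cis hydroxy acetate F7. The Mitsunobu reaction with benzoic acid on this single free hydroxyl would then invert C3 and arrive directly at 11.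

## Further compounds

F1 | step 5 | cis-ene-1,4-diol: 1-(benzoyloxymethyl)-2,3-(di-tert-butylsilanediyldioxy)cyclohex-5-ene-1,4-diol, both hydroxyls anti to the silylene | O1[C@H]2[C@@H](O[Si]1(C(C)(C)C)C(C)(C)C)[C@H](O)C=C[C@]2(COC(=O)c1ccccc1)O
F2 | step 2 | [(3aR,7aS)-2,2-di-tert-butyl-3a,7a-dihydro-1,3,2-benzodioxasilol-4-yl]lithium | O1[C@H]2[C@@H](O[Si]1(C(C)(C)C)C(C)(C)C)C=CC=C2[Li]
F3 | step 2 | (3aR,7aS)-2,2-di-tert-butyl-3a,7a-dihydro-1,3,2-benzodioxasilole-4-carbaldehyde | O1[C@H]2[C@@H](O[Si]1(C(C)(C)C)C(C)(C)C)C=CC=C2C=O
F4 | step 6 | endoperoxide diol: 1-(benzoyloxymethyl)-1,4-epidioxycyclohex-5-ene-2,3-diol, cis diol anti to the peroxide | O[C@H]1[C@@H](O)[C@H]2C=C[C@]1(COC(=O)c1ccccc1)OO2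
F5 | step 7 | 1-(benzoyloxymethyl)-3-(triethylsilyloxy)-7-oxabicyclo[4.1.0]hept-4-en-2-ol, C2 and C3 oxygens cis | O[C@H]1[C@@H](O[Si](CC)(CC)CC)C=C[C@@H]2O[C@@]21COC(=O)c1ccccc1
F6 | step 7 | 2-acetoxy-1-(benzoyloxymethyl)-3-(triethylsilyloxy)-7-oxabicyclo[4.1.0]hept-4-ene, C2 and C3 oxygens cis | CC(=O)O[C@H]1[C@@H](O[Si](CC)(CC)CC)C=C[C@@H]2O[C@@]21COC(=O)c1ccccc1
F7 | step 7 | 2-acetoxy-1-(benzoyloxymethyl)-7-oxabicyclo[4.1.0]hept-4-en-3-ol, C2 and C3 oxygens cis | CC(=O)O[C@H]1[C@@H](O)C=C[C@@H]2O[C@@]21COC(=O)c1ccccc1
A1 | alternative 1 | 2,3-bis(tert-butyldimethylsilyloxy)-1,6-bis(4-methoxybenzyloxy)cyclohex-4-ene-1-carboxylic acid | CC(C)(C)[Si](C)(C)O[C@H]1[C@H](O[Si](C)(C)C(C)(C)C)C=C[C@@H](OCc2ccc(OC)cc2)[C@@]1(OCc1ccc(OC)cc1)C(=O)O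
A2 | alternative 1 | six-membered lactone (C7, C1–C4, O) with C1 4-methoxybenzyl ether, C2 and C3 silyl ethers and an (E)-2-(4-methoxybenzyloxy)vinyl group on C4 | O=C1O[C@@H](/C=C/OCc2ccc(OC)cc2)[C@@H](O[Si](C)(C)C(C)(C)C)[C@H](O[Si](C)(C)C(C)(C)C)[C@@H]1OCc1ccc(OC)cc1
A3 | alternative 2 | 2,3-bis(tert-butyldimethylsilyloxy)-1-(tert-butyldimethylsilyloxymethyl)-7-oxabicyclo[4.1.0]hept-4-ene | CC(C)(C)[Si](C)(C)O[C@H]1[C@H](O[Si](C)(C)C(C)(C)C)C=C[C@@H]2O[C@@]21CO[Si](C)(C)C(C)(C)C
A4 | alternative 2 | 1-[(Z)-4,5,7-tris(tert-butyldimethylsilyloxy)-6-oxohept-2-enyl]tetrahydrothiophenium bromide | CC(C)(C)[Si](C)(C)OCC(=O)[C@@H](O[Si](C)(C)C(C)(C)C)[C@H](O[Si](C)(C)C(C)(C)C)/C=C\C[S+]1CCCC1.[Br-]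
A5 | alternative 3 | bromo aldehyde cycloadduct: 6-acetoxy-5-benzoyloxy-1-bromo-2-(tert-butyldimethylsilyloxy)cyclohex-3-ene-1-carbaldehyde | CC(=O)O[C@H]1[C@H](OC(=O)c2ccccc2)C=C[C@H](O[Si](C)(C)C(C)(C)C)[C@]1(Br)C=O
A6 | alternative 3 | (1E,3E)-4-(tert-butyldimethylsilyloxy)buta-1,3-dienyl benzoate | O=C(O/C=C/C=C/O[Si](C)(C)C(C)(C)C)c1ccccc1
A7 | alternative 3 | (Z)-3-acetoxy-2-bromoacrolein | CC(=O)O/C=C(\Br)C=O
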